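**Retrosynthetic overview**

- The chain is numbered from the benzylic CH2 (C1) to the terminal CH3 (C16). The unit C2–C3(=O)–C4–C5(=O)–C6 is pentane-2,4-dione in which each methyl carbon carries one extra carbon substituent: the arylmethyl carbon C1 on C2 and the n-decyl chain C7–C16 on C6.
- Target 12 is reached from its O-benzyl ether 11 by hydrogenolysis.
- Ether 11 is disconnected at C6–C7 and C1–C2 into pentane-2,4-dione 5, 1-bromodecane 6 and benzylic bromide 4, joined in one flask by two successive terminal dianion alkylations.
- Bromide 4 comes from vanillin 1 by O-benzylation, aldehyde reduction and bromination.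
- No ring is formed (the benzene ring is carried in from vanillin) and the target has no stereocentre.

Key step: step 4

Assumption: the β-diketones are written in the diketo form although they exist largely as chelated enols (the same compounds), enolate double-bond geometry is left unspecified, and LiN(i-Pr)2 (LDA) is taken from a commercial solution.

**Step 1**
Reactants: 1 vanillin (4-hydroxy-3-methoxybenzaldehyde)
Product: 2 4-(benzyloxy)-3-methoxybenzaldehyde
Conditions: BnBr, K2CO3, DMF, rt
Reagents that add atoms: benzyl bromide, BrCc1ccccc1
Why: Williamson ether synthesis, in which the phenoxide formed with K2CO3 displaces bromide from benzyl bromide by SN2 while the aldehyde is untouched by the mild base.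

**Step 2**
Reactants: 2 4-(benzyloxy)-3-methoxybenzaldehyde
Product: 3 [4-(benzyloxy)-3-methoxyphenyl]methanol
Conditions: NaBH4, MeOH, 0 °C; aqueous work-up
Reagents that add atoms: none
Why: Borohydride reduction of an aromatic aldehyde should give the primary benzylic alcohol cleanly, the two aryl ethers being inert to hydride.

**Step 3**
Reactants: 3 [4-(benzyloxy)-3-methoxyphenyl]methanol
Product: 4 4-(benzyloxy)-3-methoxybenzyl bromide (1-(benzyloxy)-4-(bromomethyl)-2-methoxybenzene)
Conditions: PBr3 (0.4 equiv), Et2O, 0 °C; cold NaHCO3 wash; used at once
Reagents that add atoms: phosphorus tribromide, BrP(Br)Br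
Why: Bromination of a primary benzylic alcohol with PBr3 proceeds through a phosphite ester that bromide displaces, and the aryl benzyl and methyl ethers should survive the short exposure at 0 °C.

**Step 4**
Reactants: 5 pentane-2,4-dione; 6 1-bromodecane; 4 4-(benzyloxy)-3-methoxybenzyl bromide
Product: 11 O-benzyl [12]-gingerdione (1-[4-(benzyloxy)-3-methoxyphenyl]hexadecane-3,5-dione), via dilithium dianion of pentane-2,4-dione 7 (not isolated), via lithium enolate of pentadecane-2,4-dione 8 (not isolated), via dilithium dianion of pentadecane-2,4-dione 9 (not isolated), via lithium enolate of the product 10 (not isolated)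
Conditions: LiN(i-Pr)2 (2.05 equiv), THF, 0 °C; 6 (1.0 equiv), 0 °C to rt; LiN(i-Pr)2 (1.05 equiv), −78 to −20 °C; 4 (1.0 equiv), −78 to 0 °C; aq. HCl
Reagents that add atoms: none
Why: Two equivalents of the amide base turn 5 into dianion 7, whose terminal carbanion is far more nucleophilic than the delocalised central enolate and displaces bromide from 6 by SN2 to form C6–C7, leaving the chelated monoenolate 8, which does not alkylate further. A third equivalent of base then removes a proton from the remaining methyl group of 8 to give dianion 9, which attacks the reactive benzylic bromide 4 by SN2 to form C1–C2, and acid work-up of enolate 10 releases 11. The closest known reaction type is the Hauser terminal (γ) alkylation of β-diketone dianions, here carried out twice in the same flask. No ring is closed and no stereocentre is created. The step needs terminal rather than central C-alkylation or O-alkylation, which the much greater nucleophilicity of the terminal carbanion and the exact base stoichiometry secure. It also needs deprotonation of 8 at the methyl rather than at the newly substituted C6 methylene, which kinetic removal of the less hindered primary proton at low temperature and fast capture by the benzylic bromide should secure; the slower electrophile 6 is therefore used first, on the symmetrical dianion where no site choice exists.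

**Step 5**
Reactants: 11 O-benzyl [12]-gingerdione
Product: 12 [12]-gingerdione (1-(4-hydroxy-3-methoxyphenyl)hexadecane-3,5-dione)
Conditions: H2 (1 atm), Pd/C (10 wt% Pd on carbon), EtOAc, rt
Reagents that add atoms: none
Why: Catalytic hydrogenolysis over Pd/C at ambient pressure should cleave only the benzylic C–O bond of the aryl benzyl ether, leaving the dialkyl β-diketone and the methyl ether intact.

**Compound list**

1 | vanillin (4-hydroxy-3-methoxybenzaldehyde) | O=Cc1ccc(O)c(OC)c1 | starting material
2 | 4-(benzyloxy)-3-methoxybenzaldehyde | O=Cc1ccc(OCc2ccccc2)c(OC)c1 | intermediate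
3 | [4-(benzyloxy)-3-methoxyphenyl]methanol | OCc1ccc(OCc2ccccc2)c(OC)c1 | intermediate
4 | 4-(benzyloxy)-3-methoxybenzyl bromide | BrCc1ccc(OCc2ccccc2)c(OC)c1 | intermediate
5 | pentane-2,4-dione | CC(=O)CC(C)=O | starting material
6 | 1-bromodecane | CCCCCCCCCCBr | starting material
7 | dilithium dianion of pentane-2,4-dione (dilithium penta-1,3-diene-2,4-diolate) | [Li+].[Li+].C=C([O-])C=C(C)[O-] | intermediate
8 | lithium enolate of pentadecane-2,4-dione | [Li+].CCCCCCCCCCCC(=O)C=C(C)[O-] | intermediate
9 | dilithium dianion of pentadecane-2,4-dione (dilithium pentadeca-1,3-diene-2,4-diolate) | [Li+].[Li+].CCCCCCCCCCCC([O-])=CC(=C)[O-] | intermediate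
10 | lithium enolate of O-benzyl [12]-gingerdione | [Li+].CCCCCCCCCCCC(=O)C=C([O-])CCc1ccc(OCc2ccccc2)c(OC)c1 | intermediate
11 | O-benzyl [12]-gingerdione (1-[4-(benzyloxy)-3-methoxyphenyl]hexadecane-3,5-dione) | CCCCCCCCCCCC(=O)CC(=O)CCc1ccc(OCc2ccccc2)c(OC)c1 | intermediate
12 | [12]-gingerdione (1-(4-hydroxy-3-methoxyphenyl)hexadecane-3,5-dione), no stereocentre | CCCCCCCCCCCC(=O)CC(=O)CCc1ccc(O)c(OC)c1 | target

**Step count**

Total: 5 steps. Longest linear sequence: 5 steps (1 → 2 → 3 → 4 → 11 → 12); compounds 5 and 6 are purchased and enter at step 4.

**Steps most likely to fail**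

1. Step 4. The second deprotonation may lose site control, with proton removal at the C6 methylene or equilibration of the dianion before capture, and proton exchange between dianion 7 and enolate 8 may lead to double decylation. The fallback builds the diketone by acylation instead of double alkylation and sets out from bromide 4 and dione 5. Central C-alkylation of 5 with 4 (K2CO3, acetone, reflux) should give 3-[4-(benzyloxy)-3-methoxybenzyl]pentane-2,4-dione F1. Retro-Claisen deacetylation (K2CO3, EtOH, reflux) then gives 4-[4-(benzyloxy)-3-methoxyphenyl]butan-2-one F2. Crossed Claisen acylation of F2 at its methyl group with methyl dodecanoate (NaH, THF, reflux; acid work-up) comes back to the route at compound 11.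

2. Step 3. The electron-rich benzylic bromide may ionise during formation or isolation and then alkylate itself or hydrolyse. The fallback avoids any benzylic halide and sets out from aldehyde 2. Dianion 9, generated in the flask from 5 and 6 as in step 4, is added to 2 at −78 °C in an aldol addition to give racemic 1-[4-(benzyloxy)-3-methoxyphenyl]-1-hydroxyhexadecane-3,5-dione F3. Acid-catalysed dehydration (TsOH, toluene, warm) gives (E)-1-[4-(benzyloxy)-3-methoxyphenyl]hexadec-1-ene-3,5-dione F4. Hydrogenation over Pd/C (H2, EtOAc) saturates the C1=C2 alkene and cleaves the benzyl ether in one operation, coming back to the route at compound 12.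

3. Step 5. Hydrogenolysis may stall through poisoning of the catalyst by traces of bromide or amine carried over from step 4, or prolonged exposure may begin to reduce the enolised diketone. The fallback replaces reductive cleavage by Lewis-acid debenzylation and sets out from compound 11. Treatment with excess BCl3 and pentamethylbenzene as benzyl-cation scavenger in CH2Cl2 at −78 °C, followed by methanol quench and aqueous work-up, should remove the benzyl group without touching the methyl ether and comes back to the route at compound 12. No new compound is made on the way.

**Further compounds**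

F1 | step 4 | 3-[4-(benzyloxy)-3-methoxybenzyl]pentane-2,4-dione | CC(=O)C(Cc1ccc(OCc2ccccc2)c(OC)c1)C(C)=O
F2 | step 4 | 4-[4-(benzyloxy)-3-methoxyphenyl]butan-2-one | CC(=O)CCc1ccc(OCc2ccccc2)c(OC)c1
F3 | step 3 | 1-[4-(benzyloxy)-3-methoxyphenyl]-1-hydroxyhexadecane-3,5-dione (racemic) | CCCCCCCCCCCC(=O)CC(=O)CC(O)c1ccc(OCc2ccccc2)c(OC)c1
F4 | step 3 | (E)-1-[4-(benzyloxy)-3-methoxyphenyl]hexadec-1-ene-3,5-dione | CCCCCCCCCCCC(=O)CC(=O)/C=C/c1ccc(OCc2ccccc2)c(OC)c1
F0 | step 5 | none | none
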